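**Plan**

- The target is a 7-hydroxy-5-methoxyisoflavone with a 3'-hydroxy-4'-methoxy-5'-prenyl ring B. The retrosynthesis first places allyl groups on O7 and O3', then cuts ring C at C3–C4 and at O1–C8a.
- This gives the ring A acid chloride 5, with fluorine at the future C8a, and the ring B enamine 15, whose two vinyl carbons become C3 and C2. O1 is supplied by water.
- Enabling feature: C8a carries O1 ortho to the C4 carbonyl, so a fluorine at C8a is activated for displacement by an enolate oxygen. Using fluorine as a stand-in for oxygen also lets O5 and O7 be set one at a time on a symmetric 2,6-difluorobenzoate.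
- Forward: ring A reaches 5 in four steps (O-allylation, methoxide for one fluorine, saponification, acid chloride). Ring B reaches 15 in five steps from 5-bromovanillin (demethylation, selective 4-O-methylation, Stille prenylation, O-allylation, Horner–Wittig enamine formation).
- Rings A and B are bought. Ring C is the only ring formed, in step 11, and one palladium-catalysed double deallylation then gives the target.
- Stereochemistry: there is no stereocentre, the prenyl alkene has no geometric isomers, and the enamine geometry is erased in step 11.

Key step: step 11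

Remark: methyl 2,6-difluoro-4-hydroxybenzoate, diphenylphosphine oxide and tributyl(3-methylbut-2-enyl)stannane are taken as catalogue compounds; enamine 15 is drawn as the E isomer expected for a conjugated β-aminostyrene, and any Z isomer would converge on the same enolate in step 11.

**Route**

Step 1
Reactants: 1 methyl 2,6-difluoro-4-hydroxybenzoate
Product: 2 methyl 2,6-difluoro-4-(prop-2-enyloxy)benzoate
Conditions: allyl bromide, K2CO3, acetone, reflux
Reagents that add atoms: allyl bromide, C=CCBr
Why: Williamson ether synthesis on an acidic phenol (para to the ester, two meta fluorines) should place the O7 allyl group with no regiochemical question.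

Step 2
Reactants: 2 methyl 2,6-difluoro-4-(prop-2-enyloxy)benzoate
Product: 3 methyl 2-fluoro-6-methoxy-4-(prop-2-enyloxy)benzoate
Conditions: NaOMe (1.1 equiv), MeOH/THF, 60 °C
Reagents that add atoms: sodium methoxide, C[O-].[Na+]
Why: Nucleophilic aromatic substitution at one of two equivalent fluorines ortho to the ester should stop at the mono-ether, since the methoxy group installed activates less than the fluorine it replaces, and methoxide matches the ester so transesterification is invisible.

Step 3
Reactants: 3 methyl 2-fluoro-6-methoxy-4-(prop-2-enyloxy)benzoate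
Product: 4 2-fluoro-6-methoxy-4-(prop-2-enyloxy)benzoic acid
Conditions: LiOH, THF/MeOH/H2O, 50 °C; then aq. HCl
Reagents that add atoms: lithium hydroxide, [Li+].[OH-]
Why: Ester saponification should spare the remaining fluorine, because the carboxylate formed deactivates the ring toward further substitution.

Step 4
Reactants: 4 2-fluoro-6-methoxy-4-(prop-2-enyloxy)benzoic acid
Product: 5 2-fluoro-6-methoxy-4-(prop-2-enyloxy)benzoyl chloride
Conditions: (COCl)2, cat. DMF, CH2Cl2, 0 °C to rt; evaporate, use crude
Reagents that add atoms: oxalyl chloride, ClC(=O)C(=O)Cl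
Why: Acid chloride formation through the Vilsmeier-type chloroiminium catalyst is neutral enough for the allyl ether and gives only gaseous by-products.

Step 5
Reactants: 6 5-bromovanillin (3-bromo-4-hydroxy-5-methoxybenzaldehyde)
Product: 7 3-bromo-4,5-dihydroxybenzaldehyde
Conditions: AlCl3, pyridine, CH2Cl2, reflux; then aq. HCl
Reagents that add atoms: none
Why: Lewis-acid ether cleavage of an ortho-hydroxyanisole works because aluminium chelated between the phenoxide and the methoxy oxygen activates the methyl group for SN2 removal by pyridine, leaving aldehyde and bromide untouched.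

Step 6
Reactants: 7 3-bromo-4,5-dihydroxybenzaldehyde
Product: 8 3-bromo-5-hydroxy-4-methoxybenzaldehyde
Conditions: MeI (1.05 equiv), Li2CO3, DMF, 45 °C
Reagents that add atoms: iodomethane, CI
Why: Regioselective Williamson methylation is expected because the hydroxyl para to the aldehyde and ortho to bromine is clearly the more acidic, so the weak base Li2CO3 should form and alkylate only that phenoxide.

Step 7
Reactants: 8 3-bromo-5-hydroxy-4-methoxybenzaldehyde
Product: 9 3-hydroxy-4-methoxy-5-(3-methylbut-2-enyl)benzaldehyde
Conditions: tributyl(3-methylbut-2-enyl)stannane, Pd(PPh3)4 (5 mol %), DMF, 90 °C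
Reagents that add atoms: tributyl(3-methylbut-2-enyl)stannane, CCCC[Sn](CCCC)(CCCC)CC=C(C)C
Why: Stille cross-coupling tolerates the free phenol and the aldehyde, and prenylstannanes are expected to deliver the allyl unit mainly through its unsubstituted carbon to give the linear prenyl arene.

Step 8
Reactants: 9 3-hydroxy-4-methoxy-5-(3-methylbut-2-enyl)benzaldehyde
Product: 10 4-methoxy-3-(3-methylbut-2-enyl)-5-(prop-2-enyloxy)benzaldehyde
Conditions: allyl bromide, K2CO3, DMF, rt
Reagents that add atoms: allyl bromide, C=CCBr
Why: Williamson ether synthesis masks O3' with the same group as O7, and doing it after the palladium coupling keeps the aryl allyl ether away from zerovalent palladium until the final step.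

Step 9
Reactants: 11 diphenylphosphine oxide; 12 morpholine
Product: 13 4-[(diphenylphosphoryl)methyl]morpholine
Conditions: paraformaldehyde, toluene, reflux (Dean–Stark)
Reagents that add atoms: paraformaldehyde (as formaldehyde), C=O
Why: Kabachnik–Fields (phospha-Mannich) condensation should occur because the iminium ion from morpholine and formaldehyde is trapped by the P–H bond of the secondary phosphine oxide.

Step 10
Reactants: 10 4-methoxy-3-(3-methylbut-2-enyl)-5-(prop-2-enyloxy)benzaldehyde; 13 4-[(diphenylphosphoryl)methyl]morpholine
Product: 15 4-{(E)-2-[4-methoxy-3-(3-methylbut-2-enyl)-5-(prop-2-enyloxy)phenyl]ethenyl}morpholine, via lithium alkoxide adduct 14 (not isolated)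
Conditions: 13, n-BuLi, THF, −78 °C; add 10, −78 to 0 °C; then KOt-Bu, rt; basic aqueous work-up, use crude
Reagents that add atoms: none
Why: Horner–Wittig enamine synthesis, in which the lithiated (aminomethyl)phosphine oxide adds to the aldehyde and exchange of lithium for potassium triggers syn-elimination of diphenylphosphinate, should give the conjugated enamine without ever handling the free arylacetaldehyde or any acid.

Step 11
Reactants: 5 2-fluoro-6-methoxy-4-(prop-2-enyloxy)benzoyl chloride; 15 4-{(E)-2-[4-methoxy-3-(3-methylbut-2-enyl)-5-(prop-2-enyloxy)phenyl]ethenyl}morpholine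
Product: 18 5-methoxy-3-[4-methoxy-3-(3-methylbut-2-enyl)-5-(prop-2-enyloxy)phenyl]-7-(prop-2-enyloxy)chromen-4-one, via enaminone 16 (not isolated), via potassium enolate 17 (not isolated)
Conditions: Et3N, CH2Cl2, 0 °C to rt; then solvent exchange to DMF, K2CO3, H2O (few equiv), 90 °C
Reagents that add atoms: water, O
Why: The β-carbon of the conjugated enamine attacks the acyl chloride (Stork enamine acylation) and Et3N removes HCl, giving the vinylogous amide 16 with the C3–C4 bond in place. Aqueous carbonate then adds hydroxide to the aminomethylene carbon and expels morpholine (addition–elimination), so O1 comes from water and the delocalised enolate 17 results. The enolate oxygen attacks C8a, the Meisenheimer adduct is stabilised by the ortho C4 carbonyl, and loss of fluoride closes ring C as a six-membered ring by intramolecular nucleophilic aromatic substitution forming O1–C8a. The closest known reaction type is the Grohe–Heitzer sequence of acylating an enamine with a 2-halobenzoyl chloride and cyclising by halide displacement, here with an enolate oxygen in place of an amine nitrogen as in its chromone variants. No stereocentre is formed and the enamine geometry is erased in 17. The step needs C- over N-acylation, secured by the nucleophilic β-carbon of the aminostyrene and the reversibility of N-acylation, and ring closure ahead of retro-Claisen loss of the formyl carbon, favoured because 17 is held as its enolate under carbonate with little water, while the single fluorine fixes the site of substitution.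

Step 12
Reactants: 18 5-methoxy-3-[4-methoxy-3-(3-methylbut-2-enyl)-5-(prop-2-enyloxy)phenyl]-7-(prop-2-enyloxy)chromen-4-one
Product: 19 7-hydroxy-3-[3-hydroxy-4-methoxy-5-(3-methylbut-2-enyl)phenyl]-5-methoxychromen-4-one (EANPDB:LEGU_00347)
Conditions: Pd(PPh3)4 (5 mol %), morpholine (excess), THF, 50 °C
Reagents that add atoms: none
Why: Tsuji–Trost-type deallylation, in which zerovalent palladium ionises both aryl allyl ethers to π-allyl complexes that morpholine captures, should free O7 and O3' in one operation without touching the C-bound prenyl group or the methyl ethers.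

**Compound list**

1 | methyl 2,6-difluoro-4-hydroxybenzoate | COC(=O)c1c(F)cc(O)cc1F | starting material
2 | methyl 2,6-difluoro-4-(prop-2-enyloxy)benzoate | COC(=O)c1c(F)cc(OCC=C)cc1F | intermediate
3 | methyl 2-fluoro-6-methoxy-4-(prop-2-enyloxy)benzoate | COC(=O)c1c(F)cc(OCC=C)cc1OC | intermediate
4 | 2-fluoro-6-methoxy-4-(prop-2-enyloxy)benzoic acid | OC(=O)c1c(F)cc(OCC=C)cc1OC | intermediate
5 | 2-fluoro-6-methoxy-4-(prop-2-enyloxy)benzoyl chloride | ClC(=O)c1c(F)cc(OCC=C)cc1OC | intermediate
6 | 5-bromovanillin (3-bromo-4-hydroxy-5-methoxybenzaldehyde) | COc1cc(C=O)cc(Br)c1O | starting material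
7 | 3-bromo-4,5-dihydroxybenzaldehyde | Oc1cc(C=O)cc(Br)c1O | intermediate
8 | 3-bromo-5-hydroxy-4-methoxybenzaldehyde | COc1c(O)cc(C=O)cc1Br | intermediate
9 | 3-hydroxy-4-methoxy-5-(3-methylbut-2-enyl)benzaldehyde | COc1c(O)cc(C=O)cc1CC=C(C)C | intermediate
10 | 4-methoxy-3-(3-methylbut-2-enyl)-5-(prop-2-enyloxy)benzaldehyde | COc1c(OCC=C)cc(C=O)cc1CC=C(C)C | intermediate
11 | diphenylphosphine oxide | O=[PH](c1ccccc1)c1ccccc1 | starting material
12 | morpholine | C1COCCN1 | starting material
13 | 4-[(diphenylphosphoryl)methyl]morpholine | O=P(CN1CCOCC1)(c1ccccc1)c1ccccc1 | intermediate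
14 | lithium 2-(diphenylphosphoryl)-1-[4-methoxy-3-(3-methylbut-2-enyl)-5-(prop-2-enyloxy)phenyl]-2-(morpholin-4-yl)ethanolate (racemic mixture of diastereomers, configuration not defined) | [Li+].[O-]C(c1cc(OCC=C)c(OC)c(CC=C(C)C)c1)C(N1CCOCC1)P(=O)(c1ccccc1)c1ccccc1 | intermediate
15 | 4-{(E)-2-[4-methoxy-3-(3-methylbut-2-enyl)-5-(prop-2-enyloxy)phenyl]ethenyl}morpholine | COc1c(OCC=C)cc(/C=C/N2CCOCC2)cc1CC=C(C)C | intermediate
16 | (E)-1-[2-fluoro-6-methoxy-4-(prop-2-enyloxy)phenyl]-2-[4-methoxy-3-(3-methylbut-2-enyl)-5-(prop-2-enyloxy)phenyl]-3-(morpholin-4-yl)prop-2-en-1-one | COc1cc(OCC=C)cc(F)c1C(=O)/C(=C/N1CCOCC1)c1cc(OCC=C)c(OC)c(CC=C(C)C)c1 | intermediate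
17 | potassium (Z)-3-[2-fluoro-6-methoxy-4-(prop-2-enyloxy)phenyl]-2-[4-methoxy-3-(3-methylbut-2-enyl)-5-(prop-2-enyloxy)phenyl]-3-oxoprop-1-en-1-olate | [K+].[O-]/C=C(\C(=O)c1c(F)cc(OCC=C)cc1OC)c1cc(OCC=C)c(OC)c(CC=C(C)C)c1 | intermediate
18 | 5-methoxy-3-[4-methoxy-3-(3-methylbut-2-enyl)-5-(prop-2-enyloxy)phenyl]-7-(prop-2-enyloxy)chromen-4-one | C=CCOc1cc(OC)c2c(c1)occ(-c1cc(OCC=C)c(OC)c(CC=C(C)C)c1)c2=O | intermediate
19 | 7-hydroxy-3-[3-hydroxy-4-methoxy-5-(3-methylbut-2-enyl)phenyl]-5-methoxychromen-4-one | COc1c(O)cc(-c2coc3cc(O)cc(OC)c3c2=O)cc1CC=C(C)C | target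

**Step count and risks**

Total step count: 12. Longest linear sequence: 7 steps (steps 5, 6, 7, 8, 10, 11, 12, from 5-bromovanillin).

Steps most likely to fail:

Step 11. Retro-Claisen loss of the formyl carbon from the hydrolysed enaminone may outrun the fluoride displacement, which is slowed by the two alkoxy groups that feed electron density into the C4 carbonyl. The fallback sets out from enaminone 16, made as in step 11 and not exposed to carbonate. Aqueous NaOH in ethanol at 50 °C is used to drive hydrolysis and deformylation on purpose, giving the deoxybenzoin 1-[2-fluoro-6-methoxy-4-(prop-2-enyloxy)phenyl]-2-[4-methoxy-3-(3-methylbut-2-enyl)-5-(prop-2-enyloxy)phenyl]ethanone F1, which is isolated. Claisen formylation of F1 with ethyl formate and KOt-Bu in dry THF (the classical deoxybenzoin formylation of isoflavone chemistry) then regenerates potassium enolate 17 in the absence of hydroxide, where any loss of the formyl group is reversible. Replacing THF by DMF and heating to 90–100 °C should close ring C by the same fluoride displacement, and the route is rejoined at 18.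

Step 10. Syn-elimination of diphenylphosphinate from the adduct may be incomplete, or the enamine may hydrolyse during work-up. The fallback sets out from aldehyde 10. Wittig reaction with the ylide from (methoxymethyl)triphenylphosphonium chloride and KOt-Bu in THF at 0 °C should give the enol ether 1-methoxy-4-(2-methoxyethenyl)-2-(3-methylbut-2-enyl)-6-(prop-2-enyloxy)benzene F2 as an E/Z mixture. Brief hydrolysis with 2 M HCl in THF at rt, tolerable because no acetal protecting group is present, should give [4-methoxy-3-(3-methylbut-2-enyl)-5-(prop-2-enyloxy)phenyl]acetaldehyde F3. Condensation of F3 with morpholine in toluene over MgSO4 then gives the enamine, and the route is rejoined at 15.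

Step 7. Allylic transposition during transmetalation could deliver the branched 1,1-dimethylallyl isomer, and protodestannylation of the prenylstannane by the free phenol could starve the coupling. The fallback sets out from bromide 8. Stille coupling with allyltributylstannane (Pd(PPh3)4, DMF, 90 °C), for which transposition gives the same product, should give 3-hydroxy-4-methoxy-5-(prop-2-enyl)benzaldehyde F4. Olefin cross-metathesis of F4 with excess 2-methylbut-2-ene and the second-generation Grubbs catalyst in CH2Cl2 at 40 °C then turns the allyl group into the prenyl group, and the route is rejoined at 9.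

**Further compounds**

F1 | step 11 | 1-[2-fluoro-6-methoxy-4-(prop-2-enyloxy)phenyl]-2-[4-methoxy-3-(3-methylbut-2-enyl)-5-(prop-2-enyloxy)phenyl]ethanone | COc1cc(OCC=C)cc(F)c1C(=O)Cc1cc(OCC=C)c(OC)c(CC=C(C)C)c1
F2 | step 10 | 1-methoxy-4-(2-methoxyethenyl)-2-(3-methylbut-2-enyl)-6-(prop-2-enyloxy)benzene (E/Z mixture) | COC=Cc1cc(OCC=C)c(OC)c(CC=C(C)C)c1
F3 | step 10 | [4-methoxy-3-(3-methylbut-2-enyl)-5-(prop-2-enyloxy)phenyl]acetaldehyde | O=CCc1cc(OCC=C)c(OC)c(CC=C(C)C)c1
F4 | step 7 | 3-hydroxy-4-methoxy-5-(prop-2-enyl)benzaldehyde | COc1c(O)cc(C=O)cc1CC=C
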